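All runs are simulated from invented constants; noise was put on by code.

In a one-step world the rate of making target would follow the enzyme times the second substrate to some power n, the apparent order. Ash was charged with twice the enzyme and twice the second substrate of alder, so the two runs can be folded into one number.

in all of them: enzyme 0.05 mol%

| flask | solid substrate | second substrate | remark |
|---|---|---|---|
| ash | 0.066 M | 0.50 equiv | the very flask that is asked about, followed so far |
| alder | 0.033 M | 0.50 equiv | run made earlier |
| flask | 0.066 M | 0.500 equiv |  |

| run | time / h | target / % | solid substrate / % |
|---|---|---|---|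
| ash | 1.00 | 0.1 | 97.4 |
| ash | 2.50 | 1.5 | 92.8 |
| ash | 5.00 | 4.7 | 86.2 |
| ash | 8.00 | 8.8 | 78.4 |
| alder | 3.00 | 2.5 | 83.1 |
| alder | 8.00 | 10.2 | 60.7 |
| alder | 15.0 | 22.2 | 28.6 |
| alder | 25.0 | 36.1 | 0.1 |

(scatter of a reading: 0.5 percentage points)

- as a solid, counted per litre of solution: solid substrate
- at the start none of the solid substrate is in solution
- what has only dissolved of solid substrate counts as not reacted

* apparent order in second substrate when 20% of the solid substrate are converted (what has only dissolved counts as not reacted) (percent change of the rate of making target for one percent more second substrate charged)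

We take the target gained from 5.00 h to 8.00 h in ash and from 3.00 h to 8.00 h in alder:

ρ = 0.887

n = ln ρ / ln 2 = −0.172, give or take 0.282

This ρ, the target made per hour per enzyme in ash over the same in alder, would be one if extra second substrate did nothing and the dissolved solid substrate stood equal in the two runs. Our reading of n lies nearer zero than its scatter. Alder's next slice, 8.00 h to 15.0 h, gives n = −0.327, so one number calls the order small but does not size it.

The forecast says 0.08, from −0.25 to 0.35, with the words “so the order in second substrate is near zero at 15–30 mM”; its sign differs from ours.

The flask gives 1.1 × 10⁻⁴. After 2.50 h it holds 0.0481% of its second substrate, with second product at 0.0330 M.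

    starting material → uncatalysed product (k = 0.290 h⁻¹)
    starting material + enzyme ⇌ complex A (K = 6.60 M⁻¹, k = 1.40 × 10⁵ M⁻¹ h⁻¹)
    solid substrate ⇌ starting material, rate k3*(cs3 - [starting material]) while solid is left; crystals form when [starting material] > cs3 (solubility = 8.80 mM, k = 0.270 h⁻¹)
    complex B → enzyme + second product (k = 1600 h⁻¹)
    second substrate + enzyme ⇌ complex B (K = 81.0 M⁻¹, k = 3.60 × 10⁶ M⁻¹ h⁻¹)
    complex A → enzyme + target (k = 1700 h⁻¹)

If twice the enzyme raised the rate in the flask by the factor 1.77 read from ash over alder, the 9.10 h to 20% conversion would shrink by the factor 0.564; the run with twice the enzyme gives 0.871.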